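## Retrosynthetic overview

- The 11‑hydroxy‑Δ6‑8‑one is traced back to a 7(11)‑en‑8‑one (isopropylidene ketone) by a late Schenck ene oxidation with singlet oxygen.
- The C3 ester is disconnected to a 3β‑alcohol and (2R,3S)‑3‑chloro‑2‑hydroxy‑2‑methylbutanoic acid, made by Sharpless epoxidation of tiglyl alcohol, oxidation and HCl opening.
- The 3β‑OH/4α‑OAc pair comes from axial hydride reduction of a 4α‑acetoxy‑3‑ketone, itself from α‑face ketohydroxylation of a Δ3 olefin.
- The decalin comes from a catalytic enantioselective, proton‑initiated transannular cyclisation of achiral germacrone (C5–C10 bond, as in germacrene → eudesmyl cation).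
- Ring order: the ten‑membered germacrane ring (the farnesyl C1–C10 closure, already present in germacrone) first, then both six‑membered rings at once by the transannular closure.

Assumption: germacrone (crystallised on scale from Geranium macrorrhizum and Curcuma oils) and (E)‑2‑methylbut‑2‑en‑1‑ol are taken as inexpensive catalogue compounds; positions use eudesmane numbering (C3 = CH–O‑ester, C4 = C(Me)OAc, C8 = C=O, α = face opposite the C10 methyl).

## Route

Step 1
Reactants: 1 germacrone
Product: 2 (5R,10R)-eudesma-3,7(11)-dien-8-one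
Conditions: chiral confined IDPi Brønsted acid (5 mol %, antipode selected for the 5R,10R series), (CF3)3COH/CH2Cl2, −40 → 0 °C
Reagents that add atoms: none
Why: Proposed new method: the chiral acid protonates C1 of the 1(10)‑olefin on one of the two rapidly interconverting planar‑chiral chair–chair conformers of achiral 1, C5 of the 4,5‑olefin closes on the C10 cation (E,E geometry gives the trans‑fused 5α‑H/10β‑Me decalin) and the chiral counter‑anion removes H‑3 from the C4 cation to give the Δ3 olefin; the closest known reaction types are the acid‑mediated transannular cyclisation of germacrone to racemic selinadienones and IDPi‑catalysed enantioselective protonative polyene cyclisation.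

Step 2
Reactants: 2 (5R,10R)-eudesma-3,7(11)-dien-8-one
Product: 3 (4S,5R,10R)-4-hydroxyeudesm-7(11)-ene-3,8-dione
Conditions: RuCl3 (1 mol %), Oxone, NaHCO3, EtOAc/MeCN/H2O (6:6:1), rt, 20 min
Reagents that add atoms: Oxone (potassium peroxymonosulfate), [K+].[O-]S(=O)(=O)OO
Why: Ru‑catalysed ketohydroxylation (RuO4 [3+2] addition, then oxidation of the ruthenate ester) takes the electron‑rich trisubstituted Δ3 olefin in preference to the hindered tetrasubstituted enone olefin and adds from the α face anti to the axial C10 methyl, so the tertiary C4 hydroxyl is α (4S) and C3 becomes the ketone.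

Step 3
Reactants: 3 (4S,5R,10R)-4-hydroxyeudesm-7(11)-ene-3,8-dione
Product: 4 (4S,5R,10R)-4-acetoxyeudesm-7(11)-ene-3,8-dione
Conditions: Ac2O, DMAP, Et3N, CH2Cl2, rt → 35 °C
Reagents that add atoms: acetic anhydride, CC(=O)OC(C)=O
Why: DMAP‑catalysed acylation (nucleophilic catalysis) of the only hydroxyl, an equatorial tertiary α‑ketol, touches no stereocentre.

Step 4
Reactants: 4 (4S,5R,10R)-4-acetoxyeudesm-7(11)-ene-3,8-dione
Product: 5 (3S,4S,5R,10R)-4-acetoxy-3-hydroxyeudesm-7(11)-en-8-one
Conditions: NaBH4 (0.5 equiv), MeOH/CH2Cl2, −78 °C; AcOH quench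
Reagents that add atoms: none
Why: Chemoselective borohydride reduction, since the α‑acetoxy saturated C3 ketone is far more electrophilic than the hindered conjugated C8 ketone; hydride attacks axially from the α face (the β face is blocked by the axial 4β‑methyl), giving the equatorial 3β‑alcohol (3S), as with 4,4‑disubstituted 3‑ketones.

Step 5
Reactants: 6 (E)-2-methylbut-2-en-1-ol
Product: 7 [(2R,3R)-2,3-dimethyloxiran-2-yl]methanol
Conditions: Ti(OiPr)4 (10 mol %), D‑(−)‑diethyl tartrate (12 mol %), TBHP, 4 Å MS, CH2Cl2, −20 °C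
Reagents that add atoms: tert-butyl hydroperoxide, CC(C)(C)OO
Why: Katsuki–Sharpless asymmetric epoxidation, in which the D‑(−)‑tartrate titanium complex delivers oxygen to the face that gives the (2R,3R) epoxide and the E geometry is carried stereospecifically into the cis‑2,3‑dimethyl oxirane.

Step 6
Reactants: 7 [(2R,3R)-2,3-dimethyloxiran-2-yl]methanol
Product: 8 (2S,3R)-2,3-dimethyloxirane-2-carboxylic acid
Conditions: RuCl3 (2 mol %), NaIO4, EtOAc/MeCN/H2O, rt
Reagents that add atoms: water, O
Why: RuO4 oxidation of the primary alcohol to the acid through the aldehyde hydrate leaves the epoxide and both stereocentres untouched (the descriptor at C2 changes only because the priorities change).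

Step 7
Reactants: 8 (2S,3R)-2,3-dimethyloxirane-2-carboxylic acid
Product: 9 (2R,3S)-3-chloro-2-hydroxy-2-methylbutanoic acid
Conditions: HCl (anhydrous), Et2O, 0 °C
Reagents that add atoms: hydrogen chloride, Cl
Why: Acid‑promoted SN2 opening of the glycidic acid, in which chloride attacks the secondary C3 (C2 is quaternary and deactivated by the carboxyl) with inversion and C2 is retained, giving the (2R,3S) chlorohydrin.

Step 8
Reactants: 5 (3S,4S,5R,10R)-4-acetoxy-3-hydroxyeudesm-7(11)-en-8-one; 9 (2R,3S)-3-chloro-2-hydroxy-2-methylbutanoic acid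
Product: 11 (3S,4S,5R,10R)-4-acetoxy-3-[(2R,3S)-3-chloro-2-hydroxy-2-methylbutanoyloxy]eudesm-7(11)-en-8-one, via Yamaguchi mixed anhydride 10 (not isolated)
Conditions: 9, 2,4,6‑Cl3C6H2COCl, Et3N, THF, 0 °C; then 5, DMAP, toluene, rt
Reagents that add atoms: none
Why: Yamaguchi esterification, in which DMAP attacks the aliphatic carbonyl of the mixed anhydride (the aryl carbonyl is shielded by two ortho chlorines) and the acylpyridinium acylates the equatorial 3β‑hydroxyl, while the tertiary hydroxyl of the acid is too hindered to compete and no stereocentre is touched.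

Step 9
Reactants: 11 (3S,4S,5R,10R)-4-acetoxy-3-[(2R,3S)-3-chloro-2-hydroxy-2-methylbutanoyloxy]eudesm-7(11)-en-8-one
Product: 13 CNP0119872.1 (3S,4S,5R,10R)-4-acetoxy-3-[(2R,3S)-3-chloro-2-hydroxy-2-methylbutanoyloxy]-11-hydroxyeudesm-6-en-8-one, via C11 hydroperoxide 12 (not isolated)
Conditions: O2, hν (white LED), tetraphenylporphyrin (1 mol %), CH2Cl2, 0 °C; then PPh3, 0 °C → rt
Reagents that add atoms: oxygen, O=O
Why: Schenck ene reaction of singlet oxygen with the s‑cis enone shows the "gem" regioselectivity seen with pulegone, so O2 bonds to C11 while the axial H‑6β on the carbon geminal to the carbonyl is abstracted and the double bond moves to C6=C7; PPh3 then reduces the tertiary hydroperoxide to the alcohol and C5 is untouched.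

## Compound list

1 | germacrone, (1(10)E,4E)-germacra-1(10),4,7(11)-trien-8-one | C/C1=C\CC(=C(C)C)C(=O)C/C(C)=C/CC1 | starting material
2 | (5R,10R)-eudesma-3,7(11)-dien-8-one (trans‑decalin; 5α‑H; 10β‑Me) | CC1=CCC[C@]2(C)CC(=O)C(=C(C)C)C[C@H]21 | intermediate
3 | (4S,5R,10R)-4-hydroxyeudesm-7(11)-ene-3,8-dione (4α‑OH; 4β‑Me) | O[C@]1(C)C(=O)CC[C@]2(C)CC(=O)C(=C(C)C)C[C@H]21 | intermediate
4 | (4S,5R,10R)-4-acetoxyeudesm-7(11)-ene-3,8-dione | CC(=O)O[C@]1(C)C(=O)CC[C@]2(C)CC(=O)C(=C(C)C)C[C@H]21 | intermediate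
5 | (3S,4S,5R,10R)-4-acetoxy-3-hydroxyeudesm-7(11)-en-8-one (3β‑OH; 4α‑OAc) | CC(=O)O[C@]1(C)[C@@H](O)CC[C@]2(C)CC(=O)C(=C(C)C)C[C@H]21 | intermediate
6 | (E)-2-methylbut-2-en-1-ol (tiglyl alcohol) | C/C=C(\C)CO | starting material
7 | [(2R,3R)-2,3-dimethyloxiran-2-yl]methanol | OC[C@@]1(C)O[C@@H]1C | intermediate
8 | (2S,3R)-2,3-dimethyloxirane-2-carboxylic acid | OC(=O)[C@@]1(C)O[C@@H]1C | intermediate
9 | (2R,3S)-3-chloro-2-hydroxy-2-methylbutanoic acid | OC(=O)[C@@](C)(O)[C@H](C)Cl | intermediate
10 | (2R,3S)-3-chloro-2-hydroxy-2-methylbutanoic 2,4,6-trichlorobenzoic anhydride (Yamaguchi mixed anhydride) | Clc1cc(Cl)c(c(Cl)c1)C(=O)OC(=O)[C@@](C)(O)[C@H](C)Cl | intermediate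
11 | (3S,4S,5R,10R)-4-acetoxy-3-[(2R,3S)-3-chloro-2-hydroxy-2-methylbutanoyloxy]eudesm-7(11)-en-8-one | CC(=O)O[C@]1(C)[C@@H](OC(=O)[C@@](C)(O)[C@H](C)Cl)CC[C@]2(C)CC(=O)C(=C(C)C)C[C@H]21 | intermediate
12 | (3S,4S,5R,10R)-4-acetoxy-3-[(2R,3S)-3-chloro-2-hydroxy-2-methylbutanoyloxy]-11-hydroperoxyeudesm-6-en-8-one | CC(=O)O[C@]1(C)[C@@H](OC(=O)[C@@](C)(O)[C@H](C)Cl)CC[C@]2(C)CC(=O)C(C(C)(C)OO)=C[C@H]21 | intermediate
13 | CNP0119872.1, (3S,4S,5R,10R)-4-acetoxy-3-[(2R,3S)-3-chloro-2-hydroxy-2-methylbutanoyloxy]-11-hydroxyeudesm-6-en-8-one | CC(=O)O[C@]1(C)[C@@H](OC(=O)[C@@](C)(O)[C@H](C)Cl)CC[C@]2(C)CC(=O)C(C(C)(C)O)=C[C@H]21 | target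

## Step count and risks

Total steps: 9. Longest linear sequence: 6 (steps 1, 2, 3, 4, 8, 9 from germacrone).

Three steps most likely to fail:

Step 1. The asymmetric version of this cyclisation is unprecedented. The enantioselectivity may be low, and proton loss from the C4 cation can also give the Δ4(15) and Δ4 olefins. Fallback: starting from 1, cyclise with p‑TsOH in CH2Cl2, which also equilibrates the exocyclic isomer to the Δ3 olefin, to obtain racemic eudesma-3,7(11)-dien-8-one F1. Resolve it by preparative chiral SFC, a resolution in place of asymmetric catalysis. The (5R,10R) enantiomer is 2, where the route is rejoined.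

Step 2. RuO4 may also attack the enone olefin or cleave the ketol. Fallback: starting from 2, dihydroxylate with OsO4 (cat.)/NMO, which is selective for the isolated trisubstituted olefin and adds from the α face, to give the cis‑diol (3R,4S,5R,10R)-3,4-dihydroxyeudesm-7(11)-en-8-one F2. Oxidise only its secondary hydroxyl with TEMPO/PhI(OAc)2 to come back to 3.

Step 8. Both partners are hindered, the 4‑acetate can migrate to the free 3‑hydroxyl under base, and the β‑chloro‑α‑hydroxy acid can self‑condense or lactonise. Fallback: starting from 5 and the epoxy acid 8, which has no free hydroxyl and no chloride, activate 8 as (2S,3R)-2,3-dimethyloxirane-2-carboxylic 2,4,6-trichlorobenzoic anhydride F3. Acylate 5 with it (DMAP, toluene) to give the epoxy ester (3S,4S,5R,10R)-4-acetoxy-3-[(2S,3R)-2,3-dimethyloxirane-2-carbonyloxy]eudesm-7(11)-en-8-one F4. Open the oxirane with anhydrous HCl in Et2O at 0 °C; chloride attacks C3′ with inversion, and the route is rejoined at 11.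

Further compounds
F1 | step 1 | racemic eudesma-3,7(11)-dien-8-one (1:1 mixture of 2 and its enantiomer) | CC1=CCC[C@]2(C)CC(=O)C(=C(C)C)C[C@H]21.CC1=CCC[C@@]2(C)CC(=O)C(=C(C)C)C[C@@H]21
F2 | step 2 | (3R,4S,5R,10R)-3,4-dihydroxyeudesm-7(11)-en-8-one | O[C@]1(C)[C@H](O)CC[C@]2(C)CC(=O)C(=C(C)C)C[C@H]21
F3 | step 8 | (2S,3R)-2,3-dimethyloxirane-2-carboxylic 2,4,6-trichlorobenzoic anhydride | Clc1cc(Cl)c(c(Cl)c1)C(=O)OC(=O)[C@@]1(C)O[C@@H]1C
F4 | step 8 | (3S,4S,5R,10R)-4-acetoxy-3-[(2S,3R)-2,3-dimethyloxirane-2-carbonyloxy]eudesm-7(11)-en-8-one | CC(=O)O[C@]1(C)[C@@H](OC(=O)[C@@]3(C)O[C@@H]3C)CC[C@]2(C)CC(=O)C(=C(C)C)C[C@H]21
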